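**Retrosynthetic overview**

1. Numbering is that of the target chromene (O1, C2, C3, C4, C4a, C5–C8, C8a). The acid 34 is unmasked last from the tricyclic enol δ-lactone 32, in which the C6 side-chain carboxyl is tied to O5 as a temporary ring.
2. Key disconnection: the dihydropyranone ring (O1–C2–C3–C4–C4a–C8a) and the C8–prenyl bond of 32 are made in one operation from the flat dihydrocoumarin 28 and prenyl carbonate 30. Pd-catalysed dearomative C8-prenylation is followed, in the same flask, by cyclodehydration of the syn-aldol hydroxyl onto C8a.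
3. Enabling feature: C8 is an sp3 quaternary carbon between C7=O and C8a–O1, so the carbocycle C4a–C5–C6–C7–C8–C8a is a dearomatised acylphloroglucinol. C-alkylation at C8 turns C8a from a phenol carbon into a vinylogous-acid carbonyl that condenses with the C2 hydroxyl. The C6 side chain reaches O5 as a six-membered lactone and so blocks the competing closure at C5.
4. 28 comes from phloroglucinol by Pechmann condensation, Friedel–Crafts propanoylation, asymmetric hydrogenation (side-chain centre), Negishi coupling with the auxiliary-derived (S)-iodide 20 (lavandulyl-type centre) and an Ipc2B-mediated syn-aldol (C2, C3).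
5. Ring order: carbocycle bought as the arene; temporary lactone ring (step 1, opened in step 16); dihydropyranone ring last (step 15).

Key step: step 15

Remark: intermediates 3–28 are named as chromen-2-ones; their C6, C7–O, C8, C8a–O, C4a, C5–O and C4 become C8, C8a–O1, C4a, C5–O, C6, C7=O and the side-chain CH of the target.

Assumption: in steps 12 and 15 the antipode of the chiral ligand or reagent named is the one expected to give the drawn configuration; the sense of induction is empirical for these substrates, and the mirror-image ligand would be used if it proved opposite. The facial sense of the catalyst in step 4 is also empirical.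

**Route**

Step 1
Reactants: 1 phloroglucinol; 2 ethyl 3-oxohexanoate
Product: 3 5,7-dihydroxy-4-propyl-2H-chromen-2-one
Conditions: MeSO3H (or conc. H2SO4), rt
Reagents that add atoms: none
Why: Pechmann condensation (transesterification, intramolecular hydroxyalkylation, dehydration) of the C3-symmetric triphenol can give only this coumarin, whose lactone later serves as the temporary ring.

Step 2
Reactants: 3 5,7-dihydroxy-4-propylcoumarin; 4 propanoyl chloride
Product: 5 5,7-dihydroxy-8-propanoyl-4-propyl-2H-chromen-2-one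
Conditions: AlCl3, PhNO2–CS2, 70 °C
Reagents that add atoms: none
Why: Friedel–Crafts acylation, for which C8 (between O1 and the 7-OH) is the established preferred site in 5,7-dihydroxy-4-alkylcoumarins; the minor 6-acyl isomer should be removable by crystallisation.

Step 3
Reactants: 5 8-propanoyl coumarin diol
Product: 6 5,7-bis(methoxymethoxy)-8-propanoyl-4-propyl-2H-chromen-2-one
Conditions: MOMCl, K2CO3, acetone, 0 °C → reflux
Reagents that add atoms: chloromethyl methyl ether (MOMCl), COCCl
Why: O-alkylation of both phenols (including the chelated 7-OH) gives small acetal ethers that should survive hydroxide, organozinc and boron triflate and come off later without protic acid.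

Step 4
Reactants: 6 bis-MOM coumarin
Product: 9 (4S)-5,7-bis(methoxymethoxy)-8-propanoyl-4-propyl-3,4-dihydro-2H-chromen-2-one, via ring-opened disodium (Z)-acrylate 7 (not isolated), via hydrogenated disodium carboxylate 8 (not isolated)
Conditions: NaOH (2.1 equiv), MeOH–H2O, 40 °C; [Ru(OAc)2(BINAP)] (1 mol%, enantiomer chosen for the (4S)-lactone), H2 (20 bar), 50 °C; then AcOH, toluene, 60 °C
Reagents that add atoms: none
Why: carboxylate-directed Ru–BINAP asymmetric hydrogenation of the ring-opened (Z)-β-aryl-β-propylacrylate (a known way to reduce 4-substituted coumarins enantioselectively) sets C4 as S by ligand control; the ketone is not touched and, O1 being the only free phenol, acidification can re-close only the original lactone.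

Step 5
Reactants: 9 (4S)-bis-MOM dihydrocoumarin
Product: 10 (4S)-6-bromo-5,7-bis(methoxymethoxy)-8-propanoyl-4-propyl-3,4-dihydro-2H-chromen-2-one
Conditions: NBS, MeCN, 0 °C → rt
Reagents that add atoms: N-bromosuccinimide, O=C1CCC(=O)N1Br
Why: electrophilic aromatic bromination at the only free ring position, which is activated by two ortho alkoxy groups and a para acyloxy group.

Step 6
Reactants: 11 (4S)-4-benzyl-1,3-oxazolidin-2-one; 12 3-methylbut-2-enoyl chloride
Product: 14 (4S)-4-benzyl-3-(3-methylbut-2-enoyl)-1,3-oxazolidin-2-one, via lithiated oxazolidinone 13 (not isolated)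
Conditions: n-BuLi, THF, −78 °C; then 12, −78 → 0 °C
Reagents that add atoms: none
Why: N-acylation of the lithiated Evans auxiliary, which avoids the amine-induced vinylketene formation that would deconjugate the acid chloride.

Step 7
Reactants: 15 3-methylbut-3-en-1-ol
Product: 16 3-methylbut-3-en-1-yl trifluoromethanesulfonate
Conditions: Tf2O, pyridine, CH2Cl2, −78 → −30 °C; cold filtration through silica, used at once
Reagents that add atoms: trifluoromethanesulfonic anhydride, O=S(=O)(OS(=O)(=O)C(F)(F)F)C(F)(F)F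
Why: O-triflation turns the unactivated primary homoallylic alcohol into an electrophile reactive enough for an imide enolate at −78 °C.

Step 8
Reactants: 14 N-senecioyl oxazolidinone; 16 homoallylic triflate
Product: 18 (4S)-4-benzyl-3-[(2S)-5-methyl-2-(prop-1-en-2-yl)hex-5-enoyl]-1,3-oxazolidin-2-one, via sodium (Z)-dienolate 17 (not isolated)
Conditions: NaHMDS, THF, −78 °C; then 16, −78 → −40 °C
Reagents that add atoms: none
Why: Evans deconjugative α-alkylation, in which γ-deprotonation gives the chelated (Z)-dienolate and the triflate attacks Cα on the face opposite the benzyl group, setting the new centre as S and leaving the isopropenyl group.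

Step 9
Reactants: 18 alkylated imide
Product: 19 (2S)-5-methyl-2-(prop-1-en-2-yl)hex-5-en-1-ol
Conditions: LiBH4, Et2O, MeOH (1 equiv), 0 °C
Reagents that add atoms: none
Why: reductive cleavage of the N-acyl oxazolidinone to the primary alcohol proceeds without enolisation, so the allylic α-centre is neither epimerised nor conjugated.

Step 10
Reactants: 19 (S)-alcohol
Product: 20 (3S)-3-(iodomethyl)-2,6-dimethylhepta-1,6-diene
Conditions: I2, PPh3, imidazole, CH2Cl2, 0 °C → rt
Reagents that add atoms: iodine, II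
Why: Appel-type (Garegg–Samuelsson) iodination at the primary carbon does not involve the stereocentre.

Step 11
Reactants: 20 (S)-iodide; 10 aryl bromide
Product: 22 (4S)-5,7-bis(methoxymethoxy)-6-[(2R)-5-methyl-2-(prop-1-en-2-yl)hex-5-en-1-yl]-8-propanoyl-4-propyl-3,4-dihydro-2H-chromen-2-one, via alkylzinc iodide 21 (not isolated)
Conditions: Zn dust (activated), LiCl, THF, 40 °C; then 10, Pd(OAc)2 (4 mol%), SPhos (8 mol%), THF, 60 °C
Reagents that add atoms: none
Why: LiCl-assisted zinc insertion into the primary C–I bond followed by Negishi sp3–sp2 coupling with a bulky biarylphosphine joins the side chain to the hindered ring carbon; the organozinc tolerates ketone, lactone and acetals, and the β-stereocentre is not involved.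

Step 12
Reactants: 22 aryl ethyl ketone; 23 acetaldehyde
Product: 26 (4S)-8-[(2S,3R)-3-hydroxy-2-methylbutanoyl]-5,7-bis(methoxymethoxy)-6-[(2R)-5-methyl-2-(prop-1-en-2-yl)hex-5-en-1-yl]-4-propyl-3,4-dihydro-2H-chromen-2-one, via (Z)-enol diisopinocampheylborinate 24 (not isolated), via boron aldolate 25 (not isolated)
Conditions: (−)-Ipc2BOTf, i-Pr2NEt, CH2Cl2, −78 → 0 °C; MeCHO, −78 → −20 °C; H2O2, pH 7 buffer, MeOH, 0 °C
Reagents that add atoms: none
Why: Paterson boron aldol, in which the (Z)-enol borinate reacts through a Zimmerman–Traxler chair to give the syn aldol and the Ipc ligands select the aldehyde face for (2S,3R); the minor syn isomer is a diastereomer (C4 and the side-chain centre are fixed) and should be removable by chromatography.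

Step 13
Reactants: 26 bis-MOM syn-aldol
Product: 28 (4S)-5,7-dihydroxy-8-[(2S,3R)-3-hydroxy-2-methylbutanoyl]-6-[(2R)-5-methyl-2-(prop-1-en-2-yl)hex-5-en-1-yl]-4-propyl-3,4-dihydro-2H-chromen-2-one, via tris(trimethylsilyl) ether 27 (not isolated)
Conditions: TMSOTf, 2,2′-bipyridyl, CH2Cl2, 0 °C; then H2O–THF, citric acid (cat.), rt
Reagents that add atoms: none
Why: silyl triflate/bipyridyl cleavage of aryl MOM ethers exchanges the acetals for silyl ethers under buffered aprotic conditions and water then frees the phenols, so no acid strong enough to protonate the 1,1-disubstituted alkenes or dehydrate the aldol is present.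

Step 14
Reactants: 29 3-methylbut-2-en-1-ol
Product: 30 tert-butyl 3-methylbut-2-en-1-yl carbonate
Conditions: Boc2O, n-Bu4NHSO4 (cat.), 30% aq. NaOH, CH2Cl2, 0 °C → rt
Reagents that add atoms: di-tert-butyl dicarbonate, CC(C)(C)OC(=O)OC(=O)OC(C)(C)C
Why: phase-transfer O-acylation gives the allylic carbonate, which ionises with Pd(0) without added base.

Step 15
Reactants: 28 dihydrocoumarin syn-aldol diphenol; 30 prenyl tert-butyl carbonate
Product: 32 (4S,6R,8R,9S)-8,9-dimethyl-6-(3-methylbut-2-en-1-yl)-6-[(2R)-5-methyl-2-(prop-1-en-2-yl)hex-5-en-1-yl]-4-propyl-3,4,8,9-tetrahydro-2H-pyrano[2,3-f]chromene-2,5,10(6H)-trione, via dearomatised hydroxy-triketone 31 (not isolated)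
Conditions: Pd2(dba)3·CHCl3 (2.5 mol%), (R,R)-N,N′-(cyclohexane-1,2-diyl)bis[2-(diphenylphosphino)benzamide] (7.5 mol%), 30 (1.05 equiv), CH2Cl2, 0 °C → rt; then PPTS (0.3 equiv), 4 Å MS, 35 °C, same flask
Reagents that add atoms: none
Why: Pd(0) ionises 30 with loss of CO2 and tert-butoxide, which deprotonates the phenol para to the ketone (O7 of the target); the phenoxide attacks the unsubstituted terminus of the π-prenyl complex through C8 (C6 of 28), the only ring carbon flanked by two free oxygens, so the arene is dearomatised to the vinylogous acid 31, any O-prenyl ether re-ionising under Pd(0) until the C-alkylated β-triketone, the thermodynamic sink, is reached. The closest known reactions are the Tsuji–Trost alkylative dearomatisation of fully substituted acylphloroglucinols, the Pd-catalysed asymmetric allylic dearomatisation of phenols, and the acid-catalysed cyclodehydration of δ-hydroxy-β-diketones to 2,3-dihydro-4H-pyran-4-ones. The pyranone ring closes by 6-exo-trig addition of the C2 hydroxyl to the newly unmasked C8a carbonyl (hemiketal) and loss of water, a net addition–elimination at a carbon that was an inert phenol carbon before dearomatisation. C8 (R) is set by the chiral ligand in what should be the matched case, because the pseudo-axial propyl group of the lactone ring lies on the face opposite to the one the prenyl group must enter; C2 (R) and C3 (S) are carried over from the syn-aldol, since the C2–O bond is never broken and C4 enolises towards C4a, not C3. The step needs C- over O-alkylation and attack at C8 rather than C4a or C6 (secured by reversible O-allylation and by C8 being the least hindered, doubly activated site), mono-prenylation (1.05 equiv of 30), and closure onto C8a rather than C5 (secured by the temporary lactone, which keeps O5 acylated); PPTS is mild enough to spare the prenyl and 1,1-disubstituted alkenes.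

Step 16
Reactants: 32 tricyclic enol lactone
Product: 34 (3S)-3-[(2R,3S,8R)-5-hydroxy-2,3-dimethyl-8-(3-methylbut-2-en-1-yl)-8-[(2R)-5-methyl-2-(prop-1-en-2-yl)hex-5-en-1-yl]-4,7-dioxo-3,4,7,8-tetrahydro-2H-chromen-6-yl]hexanoic acid, via dilithium salt 33 (not isolated)
Conditions: LiOH (3 equiv), THF–H2O (3:1), 0 °C; then 1 M HCl to pH 3, 0 °C
Reagents that add atoms: lithium hydroxide, [Li+].[OH-]
Why: the enol δ-lactone is a vinylogous anhydride and should saponify within minutes at 0 °C; the resulting carboxylate/enolate dianion resists deprotonation at C3, so the cis-2,3-dimethyl relationship should survive, and acidification gives the acid and the C5 enol.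

**Compound list**

1 | phloroglucinol (benzene-1,3,5-triol) | Oc1cc(O)cc(O)c1 | starting material
2 | ethyl 3-oxohexanoate | CCCC(=O)CC(=O)OCC | starting material
3 | 5,7-dihydroxy-4-propyl-2H-chromen-2-one | CCCC1=CC(=O)Oc2cc(O)cc(O)c12 | intermediate
4 | propanoyl chloride | CCC(Cl)=O | starting material
5 | 5,7-dihydroxy-8-propanoyl-4-propyl-2H-chromen-2-one | CCCC1=CC(=O)Oc2c(C(=O)CC)c(O)cc(O)c12 | intermediate
6 | 5,7-bis(methoxymethoxy)-8-propanoyl-4-propyl-2H-chromen-2-one | CCCC1=CC(=O)Oc2c(C(=O)CC)c(OCOC)cc(OCOC)c12 | intermediate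
7 | disodium (2Z)-3-[4,6-bis(methoxymethoxy)-2-oxido-3-propanoylphenyl]hex-2-enoate | CCC/C(=C/C(=O)[O-])c1c([O-])c(C(=O)CC)c(OCOC)cc1OCOC.[Na+].[Na+] | intermediate
8 | disodium (3S)-3-[4,6-bis(methoxymethoxy)-2-oxido-3-propanoylphenyl]hexanoate | CCC[C@@H](CC(=O)[O-])c1c([O-])c(C(=O)CC)c(OCOC)cc1OCOC.[Na+].[Na+] | intermediate
9 | (4S)-5,7-bis(methoxymethoxy)-8-propanoyl-4-propyl-3,4-dihydro-2H-chromen-2-one | CCC[C@H]1CC(=O)Oc2c(C(=O)CC)c(OCOC)cc(OCOC)c12 | intermediate
10 | (4S)-6-bromo-5,7-bis(methoxymethoxy)-8-propanoyl-4-propyl-3,4-dihydro-2H-chromen-2-one | CCC[C@H]1CC(=O)Oc2c(C(=O)CC)c(OCOC)c(Br)c(OCOC)c12 | intermediate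
11 | (4S)-4-benzyl-1,3-oxazolidin-2-one | O=C1N[C@@H](Cc2ccccc2)CO1 | starting material
12 | 3-methylbut-2-enoyl chloride | CC(C)=CC(Cl)=O | starting material
13 | lithium (4S)-4-benzyl-2-oxo-1,3-oxazolidin-3-ide | [Li+].O=C1[N-][C@@H](Cc2ccccc2)CO1 | intermediate
14 | (4S)-4-benzyl-3-(3-methylbut-2-enoyl)-1,3-oxazolidin-2-one | CC(C)=CC(=O)N1[C@@H](Cc2ccccc2)COC1=O | intermediate
15 | 3-methylbut-3-en-1-ol | C=C(C)CCO | starting material
16 | 3-methylbut-3-en-1-yl trifluoromethanesulfonate | C=C(C)CCOS(=O)(=O)C(F)(F)F | intermediate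
17 | sodium (Z)-dienolate of 14 (O− cis to the isopropenyl group) | C=C(C)/C=C(\[O-])N1[C@@H](Cc2ccccc2)COC1=O.[Na+] | intermediate
18 | (4S)-4-benzyl-3-[(2S)-5-methyl-2-(prop-1-en-2-yl)hex-5-enoyl]-1,3-oxazolidin-2-one | C=C(C)CC[C@H](C(=O)N1[C@@H](Cc2ccccc2)COC1=O)C(C)=C | intermediate
19 | (2S)-5-methyl-2-(prop-1-en-2-yl)hex-5-en-1-ol | C=C(C)CC[C@H](CO)C(C)=C | intermediate
20 | (3S)-3-(iodomethyl)-2,6-dimethylhepta-1,6-diene | C=C(C)CC[C@H](CI)C(C)=C | intermediate
21 | [(2S)-5-methyl-2-(prop-1-en-2-yl)hex-5-en-1-yl]zinc iodide | C=C(C)CC[C@H](C[Zn]I)C(C)=C | intermediate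
22 | (4S)-5,7-bis(methoxymethoxy)-6-[(2R)-5-methyl-2-(prop-1-en-2-yl)hex-5-en-1-yl]-8-propanoyl-4-propyl-3,4-dihydro-2H-chromen-2-one | CCC[C@H]1CC(=O)Oc2c(C(=O)CC)c(OCOC)c(C[C@@H](CCC(C)=C)C(C)=C)c(OCOC)c12 | intermediate
23 | acetaldehyde | CC=O | starting material
24 | (Z)-enol diisopinocampheylborinate of 22 (O–B(Ipc)2 on the former ketone carbon, Ipc from (+)-α-pinene) | CCC[C@H]1CC(=O)Oc2c(/C(OB([C@@H]3C[C@@H]4C[C@H]([C@H]3C)C4(C)C)[C@@H]3C[C@@H]4C[C@H]([C@H]3C)C4(C)C)=C/C)c(OCOC)c(C[C@@H](CCC(C)=C)C(C)=C)c(OCOC)c12 | intermediate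
25 | diisopinocampheylboron aldolate of 26 | CCC[C@H]1CC(=O)Oc2c(C(=O)[C@@H](C)[C@@H](C)OB([C@@H]3C[C@@H]4C[C@H]([C@H]3C)C4(C)C)[C@@H]3C[C@@H]4C[C@H]([C@H]3C)C4(C)C)c(OCOC)c(C[C@@H](CCC(C)=C)C(C)=C)c(OCOC)c12 | intermediate
26 | (4S)-8-[(2S,3R)-3-hydroxy-2-methylbutanoyl]-5,7-bis(methoxymethoxy)-6-[(2R)-5-methyl-2-(prop-1-en-2-yl)hex-5-en-1-yl]-4-propyl-3,4-dihydro-2H-chromen-2-one | CCC[C@H]1CC(=O)Oc2c(C(=O)[C@@H](C)[C@@H](C)O)c(OCOC)c(C[C@@H](CCC(C)=C)C(C)=C)c(OCOC)c12 | intermediate
27 | tris(trimethylsilyl) ether of 28 (both phenols and the secondary alcohol silylated) | CCC[C@H]1CC(=O)Oc2c(C(=O)[C@@H](C)[C@@H](C)O[Si](C)(C)C)c(O[Si](C)(C)C)c(C[C@@H](CCC(C)=C)C(C)=C)c(O[Si](C)(C)C)c12 | intermediate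
28 | (4S)-5,7-dihydroxy-8-[(2S,3R)-3-hydroxy-2-methylbutanoyl]-6-[(2R)-5-methyl-2-(prop-1-en-2-yl)hex-5-en-1-yl]-4-propyl-3,4-dihydro-2H-chromen-2-one | CCC[C@H]1CC(=O)Oc2c(C(=O)[C@@H](C)[C@@H](C)O)c(O)c(C[C@@H](CCC(C)=C)C(C)=C)c(O)c12 | intermediate
29 | 3-methylbut-2-en-1-ol | CC(C)=CCO | starting material
30 | tert-butyl 3-methylbut-2-en-1-yl carbonate | CC(C)=CCOC(=O)OC(C)(C)C | intermediate
31 | (4S,6R)-7-hydroxy-8-[(2S,3R)-3-hydroxy-2-methylbutanoyl]-6-(3-methylbut-2-en-1-yl)-6-[(2R)-5-methyl-2-(prop-1-en-2-yl)hex-5-en-1-yl]-4-propyl-3,4-dihydro-2H-chromene-2,5(6H)-dione (dearomatised triketone, enol form) | C=C(C)CC[C@H](C[C@@]1(CC=C(C)C)C(=O)C2=C(OC(=O)C[C@@H]2CCC)C(C(=O)[C@@H](C)[C@@H](C)O)=C1O)C(=C)C | intermediate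
32 | (4S,6R,8R,9S)-8,9-dimethyl-6-(3-methylbut-2-en-1-yl)-6-[(2R)-5-methyl-2-(prop-1-en-2-yl)hex-5-en-1-yl]-4-propyl-3,4,8,9-tetrahydro-2H-pyrano[2,3-f]chromene-2,5,10(6H)-trione (target with its CO2H lactonised onto O5) | C=C(C)CC[C@H](C[C@@]1(CC=C(C)C)C(=O)C2=C(OC(=O)C[C@@H]2CCC)C3=C1O[C@H](C)[C@H](C)C3=O)C(=C)C | intermediate
33 | dilithium salt of 34 (carboxylate and C5 enolate) | C=C(C)CC[C@H](C[C@@]1(CC=C(C)C)C(=O)C([C@@H](CCC)CC(=O)[O-])=C([O-])C2=C1O[C@H](C)[C@H](C)C2=O)C(=C)C.[Li+].[Li+] | intermediate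
34 | (3S)-3-[(2R,3S,8R)-5-hydroxy-2,3-dimethyl-8-(3-methylbut-2-en-1-yl)-8-[(2R)-5-methyl-2-(prop-1-en-2-yl)hex-5-en-1-yl]-4,7-dioxo-3,4,7,8-tetrahydro-2H-chromen-6-yl]hexanoic acid | C=C(C)CC[C@H](C[C@@]1(CC=C(C)C)C(=O)C([C@@H](CCC)CC(=O)O)=C(O)C2=C1O[C@H](C)[C@H](C)C2=O)C(=C)C | target

**Step count and risks**

Total step count: 16. Longest linear sequence: 10 steps (1, 2, 3, 4, 5, 11, 12, 13, 15, 16).

Steps most likely to fail:

Step 15. The one-pot process may suffer from insufficient facial selectivity at C8, from a second prenylation of the acidic triketone enol, or from closure by addition–elimination at the acyloxy-bearing C5 instead of at C8a. The fallback moves the ring closure to the aromatic stage and sets out from 26. Mesylation (MsCl, Et3N, CH2Cl2, 0 °C) should give the β-mesyloxy ketone F1, and DBU should eliminate it to the (E)-2-methylbut-2-enoyl ketone F2. MOM removal as in step 13 should pass through the bis(trimethylsilyl) ether F3 to the tigloyl diphenol F4. A cinchona-alkaloid-catalysed intramolecular oxa-Michael addition (quinine or quinidine, chlorobenzene, rt) is a known way to close o-tigloylphenols of this coumarin class to cis-2,3-dimethylchroman-4-ones enantioselectively, and should give the aromatic tricyclic chromanone F5. F5 has a single phenoxide and a single reasonable site of C-alkylation, so Pd-catalysed dearomative prenylation with 30 (same catalyst as step 15, C8 epimers separable as diastereomers if needed) comes back to the route at 32.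

Step 12. Enolisation of the hindered, doubly ortho-substituted aryl ketone by the bulky boron triflate may be slow, and reagent control of the aldehyde face may be poor. The fallback sets out from 22 and gives up reagent control: enolisation with Bu2BOTf/i-Pr2NEt to the (Z)-enol dibutylborinate F6 and addition of acetaldehyde is syn-selective without any chiral controller. Because C4 and the side-chain centre are already fixed, 26 and its (2R,3S)-syn isomer F7 are diastereomers and should be separable by chromatography. F7 can be recycled to 22 by base-mediated retro-aldol cleavage, and the fallback comes back to the route at 26.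

Step 4. Hydrogenation of the ring-opened acrylate may be slow or poorly selective because the aryl group is ortho-disubstituted and twisted out of conjugation. The fallback sets out from 6 and reduces the intact coumarin by copper hydride-catalysed asymmetric 1,4-hydrosilylation (Cu(OAc)2, (R)-DTBM-SEGPHOS, PMHS, t-BuOH, toluene), a known asymmetric conjugate reduction of 4-substituted coumarins that needs no ring opening. Concurrent 1,2-reduction of the aryl ketone is accepted: it would give the carbinol F8 (either epimer at the carbinol), which Dess–Martin oxidation returns to the route at 9.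

**Further compounds**

F1 | step 15 | (4S)-5,7-bis(methoxymethoxy)-8-[(2S,3R)-3-(methanesulfonyloxy)-2-methylbutanoyl]-6-[(2R)-5-methyl-2-(prop-1-en-2-yl)hex-5-en-1-yl]-4-propyl-3,4-dihydro-2H-chromen-2-one | CCC[C@H]1CC(=O)Oc2c(C(=O)[C@@H](C)[C@@H](C)OS(C)(=O)=O)c(OCOC)c(C[C@@H](CCC(C)=C)C(C)=C)c(OCOC)c12
F2 | step 15 | (4S)-5,7-bis(methoxymethoxy)-8-[(2E)-2-methylbut-2-enoyl]-6-[(2R)-5-methyl-2-(prop-1-en-2-yl)hex-5-en-1-yl]-4-propyl-3,4-dihydro-2H-chromen-2-one | CCC[C@H]1CC(=O)Oc2c(C(=O)/C(C)=C/C)c(OCOC)c(C[C@@H](CCC(C)=C)C(C)=C)c(OCOC)c12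
F3 | step 15 | (4S)-8-[(2E)-2-methylbut-2-enoyl]-6-[(2R)-5-methyl-2-(prop-1-en-2-yl)hex-5-en-1-yl]-4-propyl-5,7-bis(trimethylsilyloxy)-3,4-dihydro-2H-chromen-2-one | CCC[C@H]1CC(=O)Oc2c(C(=O)/C(C)=C/C)c(O[Si](C)(C)C)c(C[C@@H](CCC(C)=C)C(C)=C)c(O[Si](C)(C)C)c12
F4 | step 15 | (4S)-5,7-dihydroxy-8-[(2E)-2-methylbut-2-enoyl]-6-[(2R)-5-methyl-2-(prop-1-en-2-yl)hex-5-en-1-yl]-4-propyl-3,4-dihydro-2H-chromen-2-one | CCC[C@H]1CC(=O)Oc2c(C(=O)/C(C)=C/C)c(O)c(C[C@@H](CCC(C)=C)C(C)=C)c(O)c12
F5 | step 15 | (4S,8R,9S)-5-hydroxy-8,9-dimethyl-6-[(2R)-5-methyl-2-(prop-1-en-2-yl)hex-5-en-1-yl]-4-propyl-3,4,8,9-tetrahydro-2H-pyrano[2,3-f]chromene-2,10-dione | CCC[C@H]1CC(=O)Oc2c3C(=O)[C@@H](C)[C@@H](C)Oc3c(C[C@@H](CCC(C)=C)C(C)=C)c(O)c12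
F6 | step 12 | (Z)-enol dibutylborinate of 22 | CCC[C@H]1CC(=O)Oc2c(/C(OB(CCCC)CCCC)=C/C)c(OCOC)c(C[C@@H](CCC(C)=C)C(C)=C)c(OCOC)c12
F7 | step 12 | (4S)-8-[(2R,3S)-3-hydroxy-2-methylbutanoyl]-5,7-bis(methoxymethoxy)-6-[(2R)-5-methyl-2-(prop-1-en-2-yl)hex-5-en-1-yl]-4-propyl-3,4-dihydro-2H-chromen-2-one | CCC[C@H]1CC(=O)Oc2c(C(=O)[C@H](C)[C@H](C)O)c(OCOC)c(C[C@@H](CCC(C)=C)C(C)=C)c(OCOC)c12
F8 | step 4 | (4S)-8-(1-hydroxypropyl)-5,7-bis(methoxymethoxy)-4-propyl-3,4-dihydro-2H-chromen-2-one (carbinol centre undefined) | CCC[C@H]1CC(=O)Oc2c(C(O)CC)c(OCOC)cc(OCOC)c12
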